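**Retrosynthetic overview**
1. Ring D is closed last: O16 adds to the terminal alkyne C14≡C15 (5-endo cycloisomerisation). The C7 acetate is put on after that, so the acid-labile enol ether sees only basic conditions.
2. Ring C: the 9α-hydroxyl opens a C13–C16 epoxide at C13 (5-exo, inversion). C13 comes from a Sharpless epoxidation; the side chain is grown from the C11 ester by methylenation and B-alkyl Suzuki coupling (C12–C13).
3. All ring B oxygens come from the C8 ketone: Saegusa enone, methyl addition, oxidative 1,3-transposition to the 8-methyl-7-en-6-one, then syn-dihydroxylation (7β-OH, 8β-OH). The 9α-OH comes from enolate hydroxylation.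
4. Rings A and B form in one step: proton-initiated bicyclisation (bonds C4–C5 and C9–C10) of the geranylated acetoacetate, itself made by dianion alkylation.
5. The strategy rests on the trans-fused A/B decalin with the gem-dimethyl C4, the axial methyl on C10 and 5α-H, delivered together with a C8 ketone and a C9 ester as handles. Ring order: A+B, then C, then D.

Key step: step 2

Remark on numbering: labdane numbering is used for all ring compounds (decalin C1–C10, side chain C11–C16, C17 = methyl on C8, C18/C19 on C4, C20 on C10); α is the face opposite the C10 methyl.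
Assumption: the (R)-configured binaphthol·SnCl4 acid is taken to protonate the terminal alkene on the face that leads to the (5S,10S) decalin, as in cyclisations of related polyprenoids; if the sense proves opposite, the (S)-acid is used and nothing else changes.

**Step 1**
Reactants: 1 geranyl bromide; 2 methyl acetoacetate
Product: 4 methyl (6E)-7,11-dimethyl-3-oxododeca-6,10-dienoate, via dianion 3 (not isolated)
Conditions: NaH, THF, 0 °C; n-BuLi, 0 °C; then 1, 0 °C to rt; aq. HCl
Reagents that add atoms: none
Why: Alkylation of the acetoacetate dianion takes place at the more reactive terminal carbanion, and SN2 displacement of the primary allylic bromide keeps the E alkene.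

**Step 2**
Reactants: 4 methyl (6E)-7,11-dimethyl-3-oxododeca-6,10-dienoate
Product: 5 trans-decalin β-keto ester, methyl (1R,4aS,8aS)-5,5,8a-trimethyl-2-oxodecahydronaphthalene-1-carboxylate (C8 ketone, 9β ester, 5α-H, 10β-methyl)
Conditions: (R)-2-hydroxy-2'-methoxy-1,1'-binaphthyl·SnCl4 (pre-formed, 1.5 equiv), toluene, −78 °C
Reagents that add atoms: none
Why: Proposed new method: the binaphthol O–H, acidified by coordination to SnCl4, transfers its proton to C3 of the terminal alkene while the chain, folded chair–chair, closes in one antiperiplanar cation–olefin sequence (C5 adds to C4, then the enol carbon C9 adds to the C10 cation) and the enol proton is released, so the acid is not consumed. The closest known reactions are the SnCl4-promoted racemic bicyclisation of this very keto ester and the enantioselective cyclisation of homofarnesol-type polyenes by the same class of tin-activated chiral Brønsted acids; the combination with an enol terminator is new. Ring A closes 6-endo-trig at C4–C5 and ring B 6-endo-trig at C9–C10 with the enol as the terminating nucleophile. C5 and C10 are fixed relative to each other by the E alkene in the chair–chair fold (trans fusion, axial C10 methyl), C9 settles with the ester equatorial (β) because it equilibrates through the enol, and the absolute configuration is decided by the alkene face that takes the proton inside the chiral acid. The step needs the proton to go to the terminal trisubstituted alkene and not to the internal alkene or the enol, and it needs the chiral acid to outrun any achiral tin-bound substrate acid; the terminal alkene is the most accessible π-bond, and the pre-formed acid is used in excess at −78 °C in toluene to suppress the background path.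

**Step 3**
Reactants: 5 trans-decalin β-keto ester
Product: 7 9α-hydroxy-8-oxo ester (5 with a 9α-OH, ester 9β), via potassium enolate 6 (not isolated)
Conditions: KN(SiMe3)2, THF, −78 °C; then 2-(phenylsulfonyl)-3-phenyloxaziridine, −78 °C; aq. NH4Cl
Reagents that add atoms: 2-(phenylsulfonyl)-3-phenyloxaziridine, O=S(=O)(c1ccccc1)N1OC1c1ccccc1
Why: Electrophilic α-hydroxylation of the β-keto ester enolate with the Davis oxaziridine should deliver oxygen to the α-face of C9, anti to the axial C10 methyl, so that the hydroxyl is 9α and the ester stays β.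

**Step 4**
Reactants: 7 9α-hydroxy-8-oxo ester
Product: 8 bis(trimethylsilyl) derivative (9α-OSiMe3 and C7=C8 trimethylsilyl enol ether)
Conditions: Me3SiOTf, Et3N, CH2Cl2, 0 °C to rt
Reagents that add atoms: trimethylsilyl triflate, C[Si](C)(C)OS(=O)(=O)C(F)(F)F
Why: Soft enolisation with a silyl triflate and an amine can only go toward C7 because C9 is fully substituted, and the same reagent silylates the tertiary 9-hydroxyl, whose hindered silyl ether is meant to last until step 15.

**Step 5**
Reactants: 8 bis(trimethylsilyl) derivative
Product: 9 9α-(trimethylsilyloxy)-6-en-8-one methyl ester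
Conditions: Pd(OAc)2 (1.1 equiv), MeCN, rt
Reagents that add atoms: none
Why: Saegusa–Ito oxidation, in which the palladium enolate formed from the silyl enol ether loses a β-hydride from C6 and gives the C6=C7 enone.

**Step 6**
Reactants: 9 9α-(trimethylsilyloxy)-6-en-8-one methyl ester
Product: 10 tertiary allylic alcohol (8-hydroxy-8-methyl-6-ene, 9α-OSiMe3, ester; expected 8α-OH, 8β-methyl)
Conditions: MeLi, CeCl3, THF, −78 °C; AcOH quench at −78 °C
Reagents that add atoms: methyllithium, [Li]C
Why: The non-basic organocerium reagent should add 1,2 to the hindered conjugated C8 ketone faster than to the neopentyl ester, most probably anti to the pseudoaxial 9α-silyloxy group, and the configuration of this carbinol carbon is erased in step 7.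

**Step 7**
Reactants: 10 tertiary allylic alcohol
Product: 11 8-methyl-7-en-6-one methyl ester, 9α-OSiMe3
Conditions: [C5H5NH][CrO3Cl] (pyridinium chlorochromate), 4 Å MS, CH2Cl2, rt
Reagents that add atoms: pyridinium chlorochromate, [O-][Cr](=O)(=O)Cl.c1cc[nH+]cc1
Why: Babler–Dauben oxidative transposition, in which the chromate ester of the tertiary allylic alcohol undergoes a [3,3] shift to C6 and is oxidised there, so that the carbonyl moves from C8 to C6 and the methyl group stays on the C7=C8 alkene.

**Step 8**
Reactants: 11 8-methyl-7-en-6-one methyl ester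
Product: 12 6β,11-diol (8-methyl-7-ene, 9α-OSiMe3; configuration at C6 of no consequence)
Conditions: i-Bu2AlH (excess), CH2Cl2, −78 to 0 °C; Rochelle salt work-up
Reagents that add atoms: none
Why: Hydride reduction should take the ester to the C11 carbinol and the enone 1,2 to the allylic alcohol (hydride from the open α-face), and both hydroxyls are oxidised together in step 9.

**Step 9**
Reactants: 12 6β,11-diol
Product: 13 6-oxo-7-ene C11 aldehyde, 9α-OSiMe3
Conditions: Dess–Martin periodinane (excess), NaHCO3, CH2Cl2, 0 °C to rt
Reagents that add atoms: none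
Why: Dess–Martin oxidation of the primary and the allylic secondary alcohol under buffered conditions should give the non-enolisable C11 aldehyde and restore the C6 enone.

**Step 10**
Reactants: 13 6-oxo-7-ene C11 aldehyde
Product: 14 9β-vinyl 8-methyl-7-en-6-one, 9α-OSiMe3 (C11=C12)
Conditions: Ph3PCH3Br, KN(SiMe3)2, THF, 0 °C; then 13, −78 to 0 °C
Reagents that add atoms: methyltriphenylphosphonium bromide, C[P+](c1ccccc1)(c1ccccc1)c1ccccc1.[Br-]
Why: Wittig methylenation should be selective for the aldehyde, which has no α-hydrogen, over the hindered conjugated C6 ketone.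

**Step 11**
Reactants: 14 9β-vinyl 8-methyl-7-en-6-one; 15 2-bromoprop-2-en-1-ol
Product: 17 allylic alcohol with the chain C11–C12–C13(=CH2)–CH2OH on C9, via alkylborane 16 (not isolated)
Conditions: 9-BBN, THF, 0 °C to rt; then 15, PdCl2(dppf), AsPh3, K3PO4 (aq.), DMF, rt
Reagents that add atoms: none
Why: Anti-Markovnikov hydroboration of the monosubstituted alkene by 9-BBN should be faster than reduction of the hindered enone, and the primary alkylborane then undergoes B-alkyl Suzuki–Miyaura coupling with the vinyl bromide to form C12–C13.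

**Step 12**
Reactants: 17 allylic alcohol
Product: 18 epoxy alcohol (C13–C16 oxirane, 13R; C14 hydroxymethyl)
Conditions: Ti(OiPr)4 (cat.), D-(−)-diethyl tartrate, t-BuOOH, 4 Å MS, CH2Cl2, −20 °C
Reagents that add atoms: tert-butyl hydroperoxide, CC(C)(C)OO
Why: Sharpless asymmetric epoxidation, in which the titanium tartrate binds the primary allylic alcohol and D-(−)-tartrate selects the alkene face that makes C13 (R) under reagent control, while the silylated 9-hydroxyl cannot open the epoxide at this stage.

**Step 13**
Reactants: 18 epoxy alcohol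
Product: 19 epoxy aldehyde (C14 aldehyde, C13 unchanged)
Conditions: Dess–Martin periodinane, NaHCO3, CH2Cl2, 0 °C
Reagents that add atoms: none
Why: Dess–Martin oxidation gives the epoxy aldehyde, which cannot epimerise because C13 bears no hydrogen.

**Step 14**
Reactants: 19 epoxy aldehyde
Product: 20 ethynyl epoxide (C14≡C15 on C13, C13–C16 oxirane, 9α-OSiMe3)
Conditions: dimethyl (1-diazo-2-oxopropyl)phosphonate, K2CO3, MeOH, 0 °C to rt
Reagents that add atoms: dimethyl (1-diazo-2-oxopropyl)phosphonate, COP(=O)(OC)C(=[N+]=[N-])C(C)=O
Why: Seyferth–Gilbert homologation with the Ohira–Bestmann reagent converts the aldehyde into the terminal alkyne under mild carbonate conditions that should leave the epoxide and the hindered silyl ether in place.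

**Step 15**
Reactants: 20 ethynyl epoxide
Product: 21 ethynyl epoxide with free 9α-OH
Conditions: Bu4NF, AcOH, THF, 0 °C
Reagents that add atoms: none
Why: Fluoride cleaves the trimethylsilyl ether, and acetic acid buffers the alkoxide so that neither base-induced epoxide opening nor vinylogous retro-aldol cleavage of the γ-hydroxy enone should occur.

**Step 16**
Reactants: 21 ethynyl epoxide with free 9α-OH
Product: 22 9α,13-epoxide (ring C closed, 13S) with C13 ethynyl, C16 hydroxymethyl and the 8-methyl-7-en-6-one
Conditions: camphorsulfonic acid (10 mol%), CH2Cl2, 0 °C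
Reagents that add atoms: none
Why: Acid-catalysed epoxy-alcohol cyclisation, in which the 9α-hydroxyl attacks the tertiary propargylic C13 in the 5-exo mode with inversion, closes ring C, sets C13 as in the target and frees the C16 hydroxyl.

**Step 17**
Reactants: 22 ring C enone
Product: 23 7β,8β-diol (8α-methyl) 6-ketone with C13 ethynyl and C16 hydroxymethyl
Conditions: OsO4 (10 mol%), N-methylmorpholine N-oxide, citric acid, t-BuOH/H2O, rt
Reagents that add atoms: N-methylmorpholine N-oxide, C[N+]1([O-])CCOCC1; water, O; osmium tetroxide (catalytic oxygen carrier), O=[Os](=O)(=O)=O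
Why: Catalytic osmium tetroxide syn-dihydroxylation should take place on the β-face of C7=C8, anti to the pseudoaxial allylic C9–O bond of ring C, which gives 7β-OH and 8β-OH and leaves the methyl group 8α.

**Step 18**
Reactants: 23 7β,8β-diol alkynol
Product: 24 7-deacetyl compound (rings C and D closed, 7β,8β-diol)
Conditions: Mo(CO)6 (25 mol%), Et3N, Et2O, hν (350 nm); then 23, rt in the dark
Reagents that add atoms: none
Why: Alkynol cycloisomerisation through a molybdenum vinylidene, in which O16 adds to C15 in the 5-endo mode and protonation gives the 2,3-dihydrofuran, while the amine medium protects the acid-labile enol ether.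

**Step 19**
Reactants: 24 7-deacetyl compound
Product: 25 target (7β-acetate)
Conditions: Ac2O, pyridine, DMAP (cat.), CH2Cl2, 0 °C; Et3N-deactivated silica
Reagents that add atoms: acetic anhydride, CC(=O)OC(C)=O
Why: Acylation should be selective for the secondary 7β-hydroxyl because the only other free hydroxyl is the hindered tertiary one at C8, the basic conditions suit the enol ether, and the equatorial 7β-acetate next to the ketone is also the thermodynamically preferred epimer.

**Compound list**
1 | geranyl bromide | CC(C)=CCC/C(C)=C/CBr | starting material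
2 | methyl acetoacetate | COC(=O)CC(C)=O | starting material
3 | sodium lithium dianion of methyl acetoacetate (not isolated) | COC([O-])=CC([O-])=C.[Na+].[Li+] | intermediate
4 | methyl (6E)-7,11-dimethyl-3-oxododeca-6,10-dienoate | COC(=O)CC(=O)CC/C=C(\C)CCC=C(C)C | intermediate
5 | trans-decalin β-keto ester, methyl (1R,4aS,8aS)-5,5,8a-trimethyl-2-oxodecahydronaphthalene-1-carboxylate | COC(=O)[C@H]1C(=O)CC[C@H]2C(C)(C)CCC[C@]12C | intermediate
6 | potassium enolate of 5 (not isolated) | COC(=O)C1=C([O-])CC[C@H]2C(C)(C)CCC[C@]12C.[K+] | intermediate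
7 | 9α-hydroxy-8-oxo ester | COC(=O)[C@@]1(O)C(=O)CC[C@H]2C(C)(C)CCC[C@]12C | intermediate
8 | 9α-OSiMe3, C7=C8 trimethylsilyl enol ether | COC(=O)[C@@]1(O[Si](C)(C)C)C(O[Si](C)(C)C)=CC[C@H]2C(C)(C)CCC[C@]12C | intermediate
9 | 9α-(trimethylsilyloxy)-6-en-8-one methyl ester | COC(=O)[C@@]1(O[Si](C)(C)C)C(=O)C=C[C@H]2C(C)(C)CCC[C@]12C | intermediate
10 | tertiary allylic alcohol (8α-OH, 8β-methyl expected; 6-ene) | COC(=O)[C@@]1(O[Si](C)(C)C)[C@](C)(O)C=C[C@H]2C(C)(C)CCC[C@]12C | intermediate
11 | 8-methyl-7-en-6-one methyl ester, 9α-OSiMe3 | COC(=O)[C@@]1(O[Si](C)(C)C)C(C)=CC(=O)[C@H]2C(C)(C)CCC[C@]12C | intermediate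
12 | 6β,11-diol, 8-methyl-7-ene, 9α-OSiMe3 | OC[C@@]1(O[Si](C)(C)C)C(C)=C[C@@H](O)[C@H]2C(C)(C)CCC[C@]12C | intermediate
13 | 6-oxo-7-ene C11 aldehyde, 9α-OSiMe3 | O=C[C@@]1(O[Si](C)(C)C)C(C)=CC(=O)[C@H]2C(C)(C)CCC[C@]12C | intermediate
14 | 9β-vinyl 8-methyl-7-en-6-one, 9α-OSiMe3 | C=C[C@@]1(O[Si](C)(C)C)C(C)=CC(=O)[C@H]2C(C)(C)CCC[C@]12C | intermediate
15 | 2-bromoprop-2-en-1-ol | OCC(Br)=C | starting material
16 | C12 alkylborane, 9-BBN adduct of 14 (not isolated) | B1(C2CCCC1CCC2)CC[C@@]3(O[Si](C)(C)C)C(C)=CC(=O)[C@H]4C(C)(C)CCC[C@]34C | intermediate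
17 | allylic alcohol, C13(=CH2)–CH2OH side chain | OCC(=C)CC[C@@]1(O[Si](C)(C)C)C(C)=CC(=O)[C@H]2C(C)(C)CCC[C@]12C | intermediate
18 | (13R)-epoxy alcohol | OC[C@]1(CC[C@@]2(O[Si](C)(C)C)C(C)=CC(=O)[C@H]3C(C)(C)CCC[C@]23C)CO1 | intermediate
19 | epoxy aldehyde (same arrangement at C13 as 18) | O=C[C@]1(CC[C@@]2(O[Si](C)(C)C)C(C)=CC(=O)[C@H]3C(C)(C)CCC[C@]23C)CO1 | intermediate
20 | ethynyl epoxide, 9α-OSiMe3 | C#C[C@]1(CC[C@@]2(O[Si](C)(C)C)C(C)=CC(=O)[C@H]3C(C)(C)CCC[C@]23C)CO1 | intermediate
21 | ethynyl epoxide, free 9α-OH | C#C[C@]1(CC[C@@]2(O)C(C)=CC(=O)[C@H]3C(C)(C)CCC[C@]23C)CO1 | intermediate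
22 | 9α,13-epoxy (ring C) 8-methyl-7-en-6-one, C13 ethynyl, C16 hydroxymethyl | CC1=CC(=O)[C@H]2C(C)(C)CCC[C@]2(C)[C@@]12CC[C@@](CO)(C#C)O2 | intermediate
23 | 7β,8β-diol 6-ketone alkynol | O[C@H]1C(=O)[C@H]2C(C)(C)CCC[C@]2(C)[C@@]2(CC[C@@](CO)(C#C)O2)[C@@]1(C)O | intermediate
24 | 7-deacetyl compound, rings C and D closed | O[C@H]1C(=O)[C@H]2C(C)(C)CCC[C@]2(C)[C@@]2(CC[C@@]3(C=COC3)O2)[C@@]1(C)O | intermediate
25 | CNP0284584.1 | CC(=O)O[C@H]1C(=O)[C@H]2C(C)(C)CCC[C@]2(C)[C@@]2(CC[C@@]3(C=COC3)O2)[C@@]1(C)O | target

**Step count**
Total: 19 steps. Longest linear sequence: 19 steps (from 1 and 2; 15 is bought).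

**Steps most likely to fail**

1. Step 2 (new method). What may go wrong: a racemic background cyclisation through tin species bound to the β-keto ester, which lowers the enantiomeric purity, or a stop after ring A. The fallback replaces asymmetric catalysis by resolution and uses known chemistry only. It sets out from 4: SnCl4 in CH2Cl2 gives the racemic keto ester F1, and NaBH4 in MeOH reduces it to the racemic 8β-hydroxy ester F2. Esterification with (S)-O-methylmandelic acid (DCC, DMAP) gives the wanted mandelate F3 and the diastereomeric mandelate of the enantiomeric alcohol F4, which are separated by chromatography or crystallisation. K2CO3 in MeOH cleaves F3 to the enantiopure hydroxy ester F5, and Dess–Martin oxidation comes back to the route at 5.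

2. Step 17. What may go wrong: poor facial selectivity (addition from the α-face past the ring C oxygen) or low conversion on the hindered, electron-poor alkene. The fallback replaces syn-dihydroxylation by epoxide opening with inversion at C8 and equilibration at C7, and it uses exactly the α-face attack that would spoil step 17. It sets out from 22: t-BuOOH and DBU in CH2Cl2 (nucleophilic epoxidation from the α-face) give the 7α,8α-epoxy ketone F6. Aqueous HClO4 in THF opens it trans-diaxially at the tertiary C8 to the 7α,8β-diol F7. DBU in CH2Cl2 then equilibrates the α-ketol carbon C7 to the equatorial 7β-alcohol, which comes back to the route at 23.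

3. Step 11. What may go wrong: reduction of the C6 enone by the borane, sluggish hydroboration of the congested vinyl group, or β-hydride loss during the coupling. The fallback replaces hydroboration and cross-coupling by olefination and conjugate reduction. It sets out from 13: Horner–Wadsworth–Emmons reaction with dimethyl [3-(4-methoxybenzyloxy)-2-oxopropyl]phosphonate (LiCl, i-Pr2NEt, MeCN) gives the (E)-side-chain enone F8. [(Ph3P)CuH]6 reduces this less hindered enone selectively to the C13 ketone F9. Wittig methylenation (Ph3PCH3Br, KN(SiMe3)2) of the unhindered C13 ketone gives the 4-methoxybenzyl allyl ether F10, and DDQ in wet CH2Cl2 removes the benzyl group and comes back to the route at 17.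

**Further compounds**
F1 | step 2 | racemic bicyclic β-keto ester (racemate of 5, one enantiomer drawn) | COC(=O)[C@H]1C(=O)CC[C@H]2C(C)(C)CCC[C@]12C
F2 | step 2 | racemic methyl 8β-hydroxy ester (one enantiomer drawn) | COC(=O)[C@H]1[C@@H](O)CC[C@H]2C(C)(C)CCC[C@]12C
F3 | step 2 | (S)-O-methylmandelate of the (5S,10S) 8β-hydroxy ester | COC(=O)[C@H]1[C@@H](OC(=O)[C@@H](OC)c2ccccc2)CC[C@H]2C(C)(C)CCC[C@]12C
F4 | step 2 | (S)-O-methylmandelate of the enantiomeric hydroxy ester (separated and discarded) | COC(=O)[C@@H]1[C@H](OC(=O)[C@@H](OC)c2ccccc2)CC[C@@H]2C(C)(C)CCC[C@@]12C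
F5 | step 2 | enantiopure methyl 8β-hydroxy ester | COC(=O)[C@H]1[C@@H](O)CC[C@H]2C(C)(C)CCC[C@]12C
F6 | step 17 | 7α,8α-epoxy-6-ketone with ring C closed | O1[C@@H]2C(=O)[C@H]3C(C)(C)CCC[C@]3(C)[C@@]3(CC[C@@](CO)(C#C)O3)[C@]12C
F7 | step 17 | 7α,8β-dihydroxy-6-ketone (7-epimer of 23) | O[C@@H]1C(=O)[C@H]2C(C)(C)CCC[C@]2(C)[C@@]2(CC[C@@](CO)(C#C)O2)[C@@]1(C)O
F8 | step 11 | (E)-C11=C12 enone with C13 ketone and 4-methoxybenzyl ether | COc1ccc(COCC(=O)/C=C/[C@@]2(O[Si](C)(C)C)C(C)=CC(=O)[C@H]3C(C)(C)CCC[C@]23C)cc1
F9 | step 11 | C13 ketone with 4-methoxybenzyl ether | COc1ccc(COCC(=O)CC[C@@]2(O[Si](C)(C)C)C(C)=CC(=O)[C@H]3C(C)(C)CCC[C@]23C)cc1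
F10 | step 11 | 4-methoxybenzyl ether of 17 | COc1ccc(COCC(=C)CC[C@@]2(O[Si](C)(C)C)C(C)=CC(=O)[C@H]3C(C)(C)CCC[C@]23C)cc1
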